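The route cuts the oxane ring (O1, C2–C6) at C2–C3 and C5–C6. The C4 carbinol with its neighbouring methylenes C3 and C5 is bought as (S)-epichlorohydrin, while C2 and C6, each 1,3 to C4, enter as dithiane-masked acyl anions. In one flask the lithiated aryl dithiane and then the lithiated arylethyl dithiane are joined through this three-carbon bis-electrophile, forming both C–C bonds and carrying the purchased stereocentre into an (R)-carbinol flanked by two latent ketones. The step needs only two simple, achiral 2-substituted 1,3-dithianes, with all three phenols as benzyl ethers. Directed reduction, cationic ring closure and hydrogenolysis then finish the all-cis (2S,4R,6S) target.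

Key step: step 6

Remark: the target is read as the all-cis oxane (2S,4R,6S); ring compounds use oxane numbering (O1, C2 aryl, C4 hydroxyl, C6 arylethyl), and open-chain intermediates are numbered as heptanes with C1 carrying the trioxygenated aryl, so heptane C1, C3, C5 become oxane C2, C4, C6.

Step 1
Reactants: 1 3,4-dihydroxy-5-methoxybenzaldehyde (5-hydroxyvanillin)
Product: 2 3,4-bis(benzyloxy)-5-methoxybenzaldehyde
Conditions: BnBr (2.4 equiv), K2CO3, DMF, 60 °C
Reagents that add atoms: benzyl bromide, BrCc1ccccc1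
Why: Williamson etherification of both phenoxides, the aldehyde being inert; benzyl ethers are chosen because they tolerate organolithiums, Hg(ClO4)2, borohydride and mild acid and all fall in the last step.

Step 2
Reactants: 2 3,4-bis(benzyloxy)-5-methoxybenzaldehyde; 3 propane-1,3-dithiol
Product: 4 2-[3,4-bis(benzyloxy)-5-methoxyphenyl]-1,3-dithiane
Conditions: BF3·OEt2 (0.2 equiv), CH2Cl2, 0 °C → rt
Reagents that add atoms: none
Why: Lewis-acid-catalysed dithioacetalisation of an aromatic aldehyde, with substoichiometric BF3·OEt2 at 0 °C too mild to cleave the aryl benzyl ethers.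

Step 3
Reactants: 5 3-(4-hydroxyphenyl)propan-1-ol
Product: 6 3-[4-(benzyloxy)phenyl]propan-1-ol
Conditions: BnBr (1.05 equiv), K2CO3, acetone, reflux
Reagents that add atoms: benzyl bromide, BrCc1ccccc1
Why: Williamson etherification that is chemoselective for the phenol, since carbonate deprotonates only the phenolic hydroxyl and not the primary alcohol.

Step 4
Reactants: 6 3-[4-(benzyloxy)phenyl]propan-1-ol
Product: 7 3-[4-(benzyloxy)phenyl]propanal
Conditions: TEMPO (10 mol %), PhI(OAc)2 (1.1 equiv), CH2Cl2, rt
Reagents that add atoms: none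
Why: oxoammonium-mediated (TEMPO/PhI(OAc)2) oxidation of a primary alcohol, which stops at the aldehyde and leaves the benzyl ether alone.

Step 5
Reactants: 7 3-[4-(benzyloxy)phenyl]propanal; 3 propane-1,3-dithiol
Product: 8 2-{2-[4-(benzyloxy)phenyl]ethyl}-1,3-dithiane
Conditions: BF3·OEt2 (0.2 equiv), CH2Cl2, 0 °C → rt
Reagents that add atoms: none
Why: Lewis-acid-catalysed dithioacetalisation of an aliphatic aldehyde, fast enough at 0 °C to outrun aldol self-condensation.

Step 6
Reactants: 4 2-[3,4-bis(benzyloxy)-5-methoxyphenyl]-1,3-dithiane; 9 (S)-epichlorohydrin; 8 2-{2-[4-(benzyloxy)phenyl]ethyl}-1,3-dithiane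
Product: 14 (2R)-1-{2-[3,4-bis(benzyloxy)-5-methoxyphenyl]-1,3-dithian-2-yl}-3-(2-{2-[4-(benzyloxy)phenyl]ethyl}-1,3-dithian-2-yl)propan-2-ol, via lithiated aryl dithiane 10 (not isolated), via lithium chloro alkoxide 11 (not isolated), via relocated epoxide 12 (not isolated), via lithiated arylethyl dithiane 13 (not isolated)
Conditions: 4, n-BuLi, THF, −78 → −30 °C; 9 (1.05 equiv), −78 °C → rt; then 13 (1.5 equiv; from 8, t-BuLi, THF/HMPA 10:1, −78 °C), −78 → 0 °C; aq NH4Cl
Reagents that add atoms: none
Why: The sulfur-stabilised carbanion 10 attacks the unsubstituted ring carbon of 9 in an SN2 epoxide opening (forming the later C2–C3 bond), the lithium alkoxide 11 displaces the neighbouring chloride on warming to give the relocated epoxide 12, and the second carbanion 13 opens 12 at its CH2 terminus (forming the later C5–C6 bond). The closest known reaction type is the Corey–Seebach dithiane alkylation, run as a one-flask linchpin coupling of two acyl anion equivalents through epichlorohydrin. No ring of the product is closed; the only ring formed is the transient oxirane of 12, by 3-exo-tet Williamson displacement. No new stereocentre is created: the C–O carbon of 9 is never attacked, so its configuration passes unchanged into the carbinol of 14 (later C4), and the descriptor reads R only because the ligand priorities change. The selectivity needed is regiochemical, attack at the terminal epoxide carbon and not at C–Cl or the substituted carbon in both openings; ring strain and the unhindered CH2 terminus should secure this for soft lithiodithianes at low temperature, and the order of addition (aryl anion first on the S epoxide) then fixes the absolute configuration. Because 12 has no acidic dithiane proton, the more basic anion 13 is not quenched by proton transfer, provided 10 has been fully consumed by the slight excess of 9.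

Step 7
Reactants: 14 (2R)-1-{2-[3,4-bis(benzyloxy)-5-methoxyphenyl]-1,3-dithian-2-yl}-3-(2-{2-[4-(benzyloxy)phenyl]ethyl}-1,3-dithian-2-yl)propan-2-ol
Product: 15 (3R)-1-[3,4-bis(benzyloxy)-5-methoxyphenyl]-7-[4-(benzyloxy)phenyl]-3-hydroxyheptane-1,5-dione
Conditions: Hg(ClO4)2·3H2O (4.4 equiv), CaCO3, THF/H2O 5:1, 0 °C
Reagents that add atoms: water, O
Why: thiophilic Hg(ClO4)2-assisted hydrolysis of both dithioacetals (Corey–Seebach unmasking), where the carbonate buffer and 0 °C should keep the β-hydroxy diketone from dehydration or retro-aldol cleavage and the C3 stereocentre is not involved.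

Step 8
Reactants: 15 (3R)-1-[3,4-bis(benzyloxy)-5-methoxyphenyl]-7-[4-(benzyloxy)phenyl]-3-hydroxyheptane-1,5-dione
Product: 16 (1S,3R,5S)-1-[3,4-bis(benzyloxy)-5-methoxyphenyl]-7-[4-(benzyloxy)phenyl]heptane-1,3,5-triol
Conditions: Me4NBH(OAc)3 (10 equiv), MeCN/AcOH 1:1, −30 → 0 °C; aqueous work-up
Reagents that add atoms: none
Why: Evans–Saksena reduction, in which the C3 hydroxyl exchanges an acetate on boron and the resulting alkoxydiacetoxyborohydride delivers hydride internally through a chair-like six-membered transition state to each β-carbonyl in turn, which should set C5 (S) and C1 (S) both 1,3-anti to C3; only C5 has to be controlled, because C1 is ionised in step 9.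

Step 9
Reactants: 16 (1S,3R,5S)-1-[3,4-bis(benzyloxy)-5-methoxyphenyl]-7-[4-(benzyloxy)phenyl]heptane-1,3,5-triol
Product: 17 (2S,4R,6S)-2-[3,4-bis(benzyloxy)-5-methoxyphenyl]-6-{2-[4-(benzyloxy)phenyl]ethyl}oxan-4-ol
Conditions: p-TsOH·H2O (10 mol %), CH2Cl2 (0.01 M), rt
Reagents that add atoms: none
Why: Brønsted-acid-catalysed SN1 etherification (cyclodehydration), in which only the benzylic C1 hydroxyl, activated by the para-benzyloxy donor, ionises, the C5 hydroxyl closes the six-membered ring on the cation through a chair with all three substituents equatorial, and reversible re-ionisation of the benzylic ether should drain any 2,6-trans isomer into the all-cis oxane, fixing oxane C2 as S while C4 and C6 are untouched.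

Step 10
Reactants: 17 (2S,4R,6S)-2-[3,4-bis(benzyloxy)-5-methoxyphenyl]-6-{2-[4-(benzyloxy)phenyl]ethyl}oxan-4-ol
Product: 18 (2S,4R,6S)-2-(3,4-dihydroxy-5-methoxyphenyl)-6-[2-(4-hydroxyphenyl)ethyl]oxan-4-ol
Conditions: H2 (1 atm), 10% Pd/C, EtOAc, rt
Reagents that add atoms: none
Why: heterogeneous hydrogenolysis of three aryl benzyl ethers over palladium on carbon, which should be much faster than cleavage of the cyclic secondary benzylic C2–O1 bond, so that stopping after uptake of three equivalents leaves the oxane and its three stereocentres intact.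

Compound list
1 | 3,4-dihydroxy-5-methoxybenzaldehyde (5-hydroxyvanillin) | COc1cc(C=O)cc(O)c1O | starting material
2 | 3,4-bis(benzyloxy)-5-methoxybenzaldehyde | COc1cc(C=O)cc(OCc2ccccc2)c1OCc1ccccc1 | intermediate
3 | propane-1,3-dithiol | SCCCS | starting material
4 | 2-[3,4-bis(benzyloxy)-5-methoxyphenyl]-1,3-dithiane | COc1cc(C2SCCCS2)cc(OCc2ccccc2)c1OCc1ccccc1 | intermediate
5 | 3-(4-hydroxyphenyl)propan-1-ol | OCCCc1ccc(O)cc1 | starting material
6 | 3-[4-(benzyloxy)phenyl]propan-1-ol | OCCCc1ccc(OCc2ccccc2)cc1 | intermediate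
7 | 3-[4-(benzyloxy)phenyl]propanal | O=CCCc1ccc(OCc2ccccc2)cc1 | intermediate
8 | 2-{2-[4-(benzyloxy)phenyl]ethyl}-1,3-dithiane | C1CSC(CCc2ccc(OCc3ccccc3)cc2)SC1 | intermediate
9 | (S)-epichlorohydrin, (2S)-2-(chloromethyl)oxirane | ClC[C@@H]1CO1 | starting material
10 | 2-lithio-2-[3,4-bis(benzyloxy)-5-methoxyphenyl]-1,3-dithiane | COc1cc(C2([Li])SCCCS2)cc(OCc2ccccc2)c1OCc1ccccc1 | intermediate
11 | lithium (2S)-1-chloro-3-{2-[3,4-bis(benzyloxy)-5-methoxyphenyl]-1,3-dithian-2-yl}propan-2-olate | COc1cc(C2(C[C@H](O[Li])CCl)SCCCS2)cc(OCc2ccccc2)c1OCc1ccccc1 | intermediate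
12 | 2-[3,4-bis(benzyloxy)-5-methoxyphenyl]-2-{[(2S)-oxiran-2-yl]methyl}-1,3-dithiane | COc1cc(C2(C[C@H]3CO3)SCCCS2)cc(OCc2ccccc2)c1OCc1ccccc1 | intermediate
13 | 2-lithio-2-{2-[4-(benzyloxy)phenyl]ethyl}-1,3-dithiane | [Li]C1(CCc2ccc(OCc3ccccc3)cc2)SCCCS1 | intermediate
14 | (2R)-1-{2-[3,4-bis(benzyloxy)-5-methoxyphenyl]-1,3-dithian-2-yl}-3-(2-{2-[4-(benzyloxy)phenyl]ethyl}-1,3-dithian-2-yl)propan-2-ol | COc1cc(C2(C[C@H](O)CC3(CCc4ccc(OCc5ccccc5)cc4)SCCCS3)SCCCS2)cc(OCc2ccccc2)c1OCc1ccccc1 | intermediate
15 | (3R)-1-[3,4-bis(benzyloxy)-5-methoxyphenyl]-7-[4-(benzyloxy)phenyl]-3-hydroxyheptane-1,5-dione | COc1cc(C(=O)C[C@H](O)CC(=O)CCc2ccc(OCc3ccccc3)cc2)cc(OCc2ccccc2)c1OCc1ccccc1 | intermediate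
16 | (1S,3R,5S)-1-[3,4-bis(benzyloxy)-5-methoxyphenyl]-7-[4-(benzyloxy)phenyl]heptane-1,3,5-triol | COc1cc([C@@H](O)C[C@H](O)C[C@@H](O)CCc2ccc(OCc3ccccc3)cc2)cc(OCc2ccccc2)c1OCc1ccccc1 | intermediate
17 | (2S,4R,6S)-2-[3,4-bis(benzyloxy)-5-methoxyphenyl]-6-{2-[4-(benzyloxy)phenyl]ethyl}oxan-4-ol | COc1cc([C@@H]2C[C@H](O)C[C@H](CCc3ccc(OCc4ccccc4)cc3)O2)cc(OCc2ccccc2)c1OCc1ccccc1 | intermediate
18 | (2S,4R,6S)-2-(3,4-dihydroxy-5-methoxyphenyl)-6-[2-(4-hydroxyphenyl)ethyl]oxan-4-ol | COc1cc([C@@H]2C[C@H](O)C[C@H](CCc3ccc(O)cc3)O2)cc(O)c1O | target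

Total step count: 10.
Longest linear sequence: 8 steps (steps 3, 4, 5, 6, 7, 8, 9, 10, from 5 to 18).

Steps most likely to fail

Step 6. The relocated epoxide may not form cleanly before the second anion arrives. The hindered, strongly basic anion 13 may transfer a proton or isomerise the epoxide instead of adding. Part of the stabilised anion 10 may displace chloride directly, which would erode the enantiomeric purity. The fallback replaces the one-flask union by two separate two-component unions in the reverse order with the antipodal linchpin. It sets out from 8: anion 13 is added to (R)-epichlorohydrin (ClC[C@H]1CO1) in THF at −78 °C and the mixture is quenched cold, to give the chlorohydrin (2R)-1-chloro-3-(2-{2-[4-(benzyloxy)phenyl]ethyl}-1,3-dithian-2-yl)propan-2-ol F1. K2CO3 in MeOH at rt closes this to the isolated epoxide 2-{2-[4-(benzyloxy)phenyl]ethyl}-2-{[(2R)-oxiran-2-yl]methyl}-1,3-dithiane F2, whose enantiomeric purity can be checked before use. The less basic anion 10, made from 4 with n-BuLi, then opens F2 at its CH2 terminus in THF (−78 °C → rt), and the route is rejoined at 14.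

Step 8. Hydride delivery may be incomplete or poorly face-selective at the C5 carbonyl when a single hydroxyl has to direct two reductions. The fallback uses one directed Tishchenko reduction followed by a kinetically controlled reductive etherification, which also replaces step 9. It sets out from 15: SmI2 (30 mol %) and benzaldehyde in THF at −10 °C should give, by Evans–Tishchenko hydride transfer within the C3 hemiacetal, the anti hydroxy ester (3R,5S)-1-[3,4-bis(benzyloxy)-5-methoxyphenyl]-7-[4-(benzyloxy)phenyl]-5-hydroxy-1-oxoheptan-3-yl benzoate F3. This compound, in equilibrium with its cyclic hemiketal form, is treated with Et3SiH and BF3·OEt2 in CH2Cl2 at −40 °C. Axial hydride delivery to the 2-aryl oxocarbenium ion should then give the 2,6-cis oxane (2S,4R,6S)-2-[3,4-bis(benzyloxy)-5-methoxyphenyl]-6-{2-[4-(benzyloxy)phenyl]ethyl}oxan-4-yl benzoate F4. K2CO3 in MeOH removes the benzoate, and the route is rejoined at 17.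

Step 9. Ionisation may be slow, the benzylic cation may eliminate to the styrene or be captured intermolecularly by an electron-rich arene, or equilibration to the 2,6-cis isomer may be incomplete. The fallback sets oxane C2 under kinetic instead of thermodynamic control. It sets out from 16: MnO2 in CH2Cl2 at rt should oxidise only the benzylic carbinol, to give (3R,5S)-1-[3,4-bis(benzyloxy)-5-methoxyphenyl]-7-[4-(benzyloxy)phenyl]-3,5-dihydroxyheptan-1-one F5. Through its cyclic hemiketal form this is reduced with Et3SiH and BF3·OEt2 in CH2Cl2 at −40 °C, where axial hydride attack on the oxocarbenium ion places the aryl group equatorial, and the route is rejoined at 17.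

Further compounds
F1 | step 6 | (2R)-1-chloro-3-(2-{2-[4-(benzyloxy)phenyl]ethyl}-1,3-dithian-2-yl)propan-2-ol | ClC[C@H](O)CC1(CCc2ccc(OCc3ccccc3)cc2)SCCCS1
F2 | step 6 | 2-{2-[4-(benzyloxy)phenyl]ethyl}-2-{[(2R)-oxiran-2-yl]methyl}-1,3-dithiane | C1CSC(CCc2ccc(OCc3ccccc3)cc2)(C[C@@H]2CO2)SC1
F3 | step 8 | (3R,5S)-1-[3,4-bis(benzyloxy)-5-methoxyphenyl]-7-[4-(benzyloxy)phenyl]-5-hydroxy-1-oxoheptan-3-yl benzoate | COc1cc(C(=O)C[C@H](OC(=O)c2ccccc2)C[C@@H](O)CCc2ccc(OCc3ccccc3)cc2)cc(OCc2ccccc2)c1OCc1ccccc1
F4 | step 8 | (2S,4R,6S)-2-[3,4-bis(benzyloxy)-5-methoxyphenyl]-6-{2-[4-(benzyloxy)phenyl]ethyl}oxan-4-yl benzoate | COc1cc([C@@H]2C[C@H](OC(=O)c3ccccc3)C[C@H](CCc3ccc(OCc4ccccc4)cc3)O2)cc(OCc2ccccc2)c1OCc1ccccc1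
F5 | step 9 | (3R,5S)-1-[3,4-bis(benzyloxy)-5-methoxyphenyl]-7-[4-(benzyloxy)phenyl]-3,5-dihydroxyheptan-1-one | COc1cc(C(=O)C[C@H](O)C[C@@H](O)CCc2ccc(OCc3ccccc3)cc2)cc(OCc2ccccc2)c1OCc1ccccc1
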